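The numbers in the tables are calculated on assumed constants, and the scatter is random.

I started from the rings.

| flask | first end groups | second end groups | temperature | remark | time |
|---|---|---|---|---|---|
| summer | 0.50 M | 0.50 M | 10 °C | run made earlier |  |
| winter | 0.70 M | 0.50 M | 25 °C | run made earlier |  |
| noon | 1.1 M | 0.50 M | 10 °C | run made earlier |  |
| east | 0.50 M (fed, over 25 min) | 0.500 M | 25 °C | all else is in the flask from the start; the feed brings no volume worth counting | 30 min |
| north-west | 0.50 M (fed, over 25 min) | 0.500 M |  | the addition at −15 °C, then warmed to 25 °C; the feed brings no volume worth counting | 30 min |
| north-east | 0.50 M | 0.500 M (in portions, 4, over 25 min) | 25 °C | first portion at the start, last at 25 min | 30 min |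
| north | 0.50 M | 0.500 M (fed, over 25 min) | 25 °C | all else is in the flask from the start; the feed brings no volume worth counting | 30 min |

| run | time / min | links / % | rings / % | first end groups / % |
|---|---|---|---|---|
| summer | 10.0 | 21.9 | 0 | 77.2 |
| summer | 20.0 | 33.5 | 1.7 | 65.1 |
| summer | 30.0 | 39.4 | 0 | 59.0 |
| summer | 40.0 | 43.2 | 0.9 | 55.7 |
| winter | 3.00 | 18.2 | 0.2 | 79.8 |
| winter | 8.00 | 28.2 | 1.3 | 68.2 |
| winter | 15.0 | 32.8 | 2.8 | 62.9 |
| winter | 25.0 | 32.6 | 4.2 | 59.6 |
| noon | 4.00 | 13.4 | 2.3 | 88.3 |
| noon | 8.00 | 17.1 | 0 | 82.3 |
| noon | 20.0 | 24.4 | 1.4 | 74.2 |
| noon | 50.0 | 30.7 | 0.7 | 67.0 |

(standard deviation of a reading: 1 percentage point)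

- the earlier runs were read with a standard deviation of 1 percentage point
- what may be going on: first end groups + second end groups -> links; first end groups + second end groups -> rings; 2 second end groups -> self-condensation product; second end groups -> decomposed reagent; second end groups + links -> over-reaction product

- the flask that comes out highest in share of links in links plus rings, or "all alike" when all lie within 1.5 percentage points (east / north-west / north-east / north / all alike)
- share of links in links plus rings at the end, east
- share of links in links plus rings at the end, north-west
- share of links in links plus rings at the end, north-east
- share of links in links plus rings at the end, north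

Did rings go with links? In the winter run, between 15.0 min and 25.0 min, links read 32.8% and then 32.6% of the charge, while rings read 2.8% and then 4.2%, each reading with a scatter of 1 percentage point. So I read rings as running by the clock. I named the ring clock the fraction of the free first end groups that turns to rings each warm minute, read from those winter readings as 0.00229 min⁻¹. I replaced the falling curve of first end groups by its mean, 0.613 of the charge, and the two end readings lie 3.3 points apart, a gap much smaller than that mean.

How long does north-west run on that clock? Summer's highest ring reading was 1.7% at 10 °C, so I counted none from the addition at −15 °C. That left 5.00 min of warmth.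

What do those minutes yield in north-west? Winter also started with 0.50 M of second end groups, though with 0.70 M of first end groups against 0.50 M in north-west, and near 5.50 min the mean of its two readings put free first end groups at about 0.740 of the charge. As an estimate I took 0.260 as the fraction used in north-west, and counted it as links plus rings. The clock gave rings of 0.00994, so the link share (the selectivity) came to 96.2%. East, north-east and north stay warm for the whole 30 min, and winter's last readings gave a share of 88.6%, lower than my north-west figure, so I chose north-west.

The forecast also named north-west, with east 86%, north-west 97%, north-east 92.5% and north 91.5%. Its north-west figure stood a little above mine, and for that flask it spoke of “a short, concentrated warm spell”.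

The flasks gave east 86.0%, north-west 97.1%, north-east 88.9% and north 89.1%, with north-west highest.

    first end groups + second end groups → links (k = 0.231 M⁻¹ min⁻¹, Ea = 57.0 kJ mol⁻¹)
    first end groups + second end groups → rings, rate k2*[first end groups] as long as [second end groups] is above zero (k = 0.00210 min⁻¹, Ea = 91.0 kJ mol⁻¹)
    2 second end groups → self-condensation product (k = 0.120 M⁻¹ min⁻¹, Ea = 75.0 kJ mol⁻¹)
    second end groups → decomposed reagent (k = 0.0423 min⁻¹, Ea = 94.0 kJ mol⁻¹)
    second end groups + links → over-reaction product (k = 0.0873 M⁻¹ min⁻¹, Ea = 74.0 kJ mol⁻¹)
    (constants at 25 °C)

A neighbour of north-west, charged with 0.12 M of second end groups, took the same reckoning. The clock, run for 5.00 min on first end groups taken as averaging 0.950 of the charge, gave rings of 1.09%. Against that neighbour's links of 8.86%, this made a link share of 89.0%, and the flask gave 89.9%. North-west's own share has moved by 5 points at a charge of 0.157 M of second end groups.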